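**Retrosynthetic overview**

1. The target is catechin-(4α→6)-catechin-(4α→6)-epicatechin. The last two operations are hydroboration–oxidation of a 4H-chromene in the middle unit (C2 and C3 set from C4) and global hydrogenolysis (fourteen benzyl ethers, one C–Br bond).
2. Key disconnection: ring C of the middle unit is cut at C4–C4a and O1–C2 into a phenol and a chalcone ([3+3]). The feature that allows this: ring A of the middle unit is a phloroglucinol ring carrying the upper unit on C6, para to C8a–O1, while the lower unit sits on C4 of ring C. Without ring C this ring A is symmetric about the C6···C8a axis, so both carbons ortho to the phenol oxygen are the same and only the 4→6 pattern can form.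
3. Phenol half: (+)-catechin is benzylated, oxidised at C4 and arylated 4α by a silylated 3,5-bis(benzyloxy)phenol.
4. Chalcone half: (−)-epicatechin is benzylated, blocked at C8 with bromine, formylated at C6 and condensed with 3',4'-bis(benzyloxy)acetophenone.
5. Ring order: the pyran rings of the upper and lower units come with the two flavanols; only ring C of the middle unit is built (step 14).

Key step: step 14

Naming remark: flavan numbering is used for each unit; α is the face of that unit's C2 aryl group, β the other face.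
Assumption: the (R) acid is taken to open the chalcone face that leads to the 4α-aryl chromene; if a trial with 3,5-bis(benzyloxy)phenol shows the opposite sense, the (S) acid is used and nothing else changes.

**Route**

Step 1
Reactants: 1 (+)-catechin
Product: 2 5,7,3',4'-tetra-O-benzyl-(+)-catechin, (2R,3S)
Conditions: BnBr (4.2 equiv), K2CO3, DMF, 0 °C to rt
Reagents that add atoms: benzyl bromide, BrCc1ccccc1
Why: Williamson etherification with a carbonate base should alkylate only the four phenols and, being mild and cold, should leave C2 unepimerised.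

Step 2
Reactants: 2 5,7,3',4'-tetra-O-benzyl-(+)-catechin
Product: 3 3,5,7,3',4'-penta-O-benzyl-(+)-catechin
Conditions: NaH, BnBr, n-Bu4NI (cat.), THF, 0 °C to rt
Reagents that add atoms: benzyl bromide, BrCc1ccccc1
Why: Williamson etherification of the secondary alkoxide should proceed cleanly, since with all phenols capped no quinone methide pathway can epimerise C2.

Step 3
Reactants: 3 3,5,7,3',4'-penta-O-benzyl-(+)-catechin
Product: 4 (2R,3S,4S)-3,5,7,3',4'-pentakis(benzyloxy)-4-(2-ethoxyethoxy)flavan (4β ether)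
Conditions: DDQ (2 equiv), 2-ethoxyethanol (5 equiv), CH2Cl2, rt
Reagents that add atoms: 2-ethoxyethanol, CCOCCO
Why: DDQ benzylic oxidation should abstract hydride from C4 (cation stabilised by the 5,7-dialkoxy ring A) and the alcohol should trap it anti to the C2 aryl group; the C4 configuration is lost again in step 6.

Step 4
Reactants: 5 phloroglucinol
Product: 6 3,5-bis(benzyloxy)phenol
Conditions: NaH (2.0 equiv), BnCl (2.0 equiv), DMF, 0 °C to rt; chromatography
Reagents that add atoms: benzyl chloride, ClCc1ccccc1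
Why: Williamson etherification of the threefold-symmetric triol with two equivalents of electrophile should give the dibenzyl ether as the main part of a statistical mixture, separable from the mono- and tribenzyl ethers.

Step 5
Reactants: 6 3,5-bis(benzyloxy)phenol
Product: 7 [3,5-bis(benzyloxy)phenoxy]triisopropylsilane
Conditions: i-Pr3SiCl, imidazole, DMF, rt
Reagents that add atoms: chlorotriisopropylsilane, CC(C)[Si](Cl)(C(C)C)C(C)C
Why: Imidazole-promoted silylation should mask the oxygen that becomes O1 of the middle unit with a fluoride-labile group bulky enough to screen its two ortho carbons.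

Step 6
Reactants: 4 4β-(2-ethoxyethoxy) ether of penta-O-benzylcatechin; 7 [3,5-bis(benzyloxy)phenoxy]triisopropylsilane (3 equiv)
Product: 8 3,5,7,3',4'-penta-O-benzylcatechin bearing a 2,6-bis(benzyloxy)-4-(triisopropylsilyloxy)phenyl group at C4α (2,3-trans-3,4-trans)
Conditions: Me3SiOTf (0.2 equiv), CH2Cl2, −78 to −40 °C
Reagents that add atoms: none
Why: Lewis-acid ionisation of the C4 ether gives the benzylic cation, which should undergo Friedel–Crafts arylation by the carbon of 7 para to the silyloxy group (the ortho carbons are screened by the silyl group) on the face anti to the C3 benzyloxy group, placing the aryl group 4α as is usual for 2,3-trans flavan C4 cations.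

Step 7
Reactants: 8 C4α-aryl silyl ether
Product: 9 4-(3,5,7,3',4'-penta-O-benzylcatechin-4α-yl)-3,5-bis(benzyloxy)phenol
Conditions: n-Bu4NF, AcOH (1:1), THF, 0 °C
Reagents that add atoms: none
Why: Fluoride cleavage of the aryl silyl ether is fast, and the acetic acid buffer should keep the very electron-rich phenoxide from air oxidation while the benzyl ethers and the C4–aryl bond stay untouched.

Step 8
Reactants: 10 (−)-epicatechin
Product: 11 5,7,3',4'-tetra-O-benzyl-(−)-epicatechin, (2R,3R)
Conditions: BnBr (4.2 equiv), K2CO3, DMF, 0 °C to rt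
Reagents that add atoms: benzyl bromide, BrCc1ccccc1
Why: Williamson etherification of the four phenols under carbonate should leave the C3 alcohol and the 2,3-cis configuration intact.

Step 9
Reactants: 11 5,7,3',4'-tetra-O-benzyl-(−)-epicatechin
Product: 12 3,5,7,3',4'-penta-O-benzyl-(−)-epicatechin
Conditions: NaH, BnBr, n-Bu4NI (cat.), THF, 0 °C to rt
Reagents that add atoms: benzyl bromide, BrCc1ccccc1
Why: Williamson etherification of the C3 alkoxide should give the pentabenzyl ether and remove the only group that would interfere with the formylation.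

Step 10
Reactants: 12 3,5,7,3',4'-penta-O-benzyl-(−)-epicatechin
Product: 13 8-bromo-3,5,7,3',4'-penta-O-benzylepicatechin
Conditions: NBS (1.0 equiv), CH2Cl2, −78 °C to rt
Reagents that add atoms: N-bromosuccinimide, O=C1CCC(=O)N1Br
Why: Electrophilic aromatic bromination of benzylated flavan-3-ols is selective for C8 of ring A, so the bromine should block C8 and leave C6 as the only activated ring A carbon.

Step 11
Reactants: 13 8-bromo-3,5,7,3',4'-penta-O-benzylepicatechin
Product: 15 8-bromo-6-formyl-3,5,7,3',4'-penta-O-benzylepicatechin, via C6 iminium chloride 14 (not isolated)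
Conditions: POCl3, DMF, ClCH2CH2Cl, 0 to 70 °C; then H2O
Reagents that add atoms: N,N-dimethylformamide, CN(C)C=O (formyl carbon); water, O (carbonyl oxygen)
Why: Vilsmeier–Haack formylation should occur at C6, the one open carbon activated by three oxygens (ortho to both benzyloxy groups, para to O1), as trialkoxybenzenes formylate between two alkoxy groups, while ring B is much less activated.

Step 12
Reactants: 16 3',4'-dihydroxyacetophenone
Product: 17 3',4'-bis(benzyloxy)acetophenone
Conditions: BnBr (2.2 equiv), K2CO3, DMF, 60 °C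
Reagents that add atoms: benzyl bromide, BrCc1ccccc1
Why: Williamson etherification of both phenols should be straightforward, since the methyl ketone is not alkylated by carbonate.

Step 13
Reactants: 15 8-bromo-6-formyl-penta-O-benzylepicatechin; 17 3',4'-bis(benzyloxy)acetophenone
Product: 19 (E)-1-[3,4-bis(benzyloxy)phenyl]-3-(8-bromo-3,5,7,3',4'-penta-O-benzylepicatechin-6-yl)prop-2-en-1-one, via aldol adduct 18 (not isolated)
Conditions: KOH (50% aq.), EtOH/THF, rt to 40 °C
Reagents that add atoms: none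
Why: Claisen–Schmidt condensation of a non-enolisable aldehyde with the methyl ketone, followed by E1cB dehydration, should give the conjugated (E)-enone, and with every phenol benzylated the base cannot epimerise C2 of the epicatechin unit.

Step 14
Reactants: 9 catechin-4α-yl 3,5-bis(benzyloxy)phenol; 19 (E)-chalcone from 8-bromo-6-formylepicatechin
Product: 22 protected trimer whose middle unit is a 2,4-diaryl-4H-chromene (lower unit 4α), via ketone adduct 20 (not isolated), via cyclic hemiketal 21 (not isolated)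
Conditions: (R)-3,3'-bis(2,4,6-triisopropylphenyl)-1,1'-binaphthyl-2,2'-diyl hydrogen phosphate [(R)-TRIP] (20 mol %), 4 Å molecular sieves, toluene, 40 °C
Reagents that add atoms: none
Why: The acid binds the phenol O–H through P=O and the chalcone carbonyl through P–OH, so that an ortho carbon of 9 adds to the β-carbon of 19 (Friedel–Crafts conjugate addition, C4–C4a) and rearomatisation gives ketone 20. Ring C of the middle unit then closes by 6-exo-trig addition of the phenol oxygen to the ketone (hemiketal 21, O1–C2), and acid-promoted loss of water, held by the sieves, leaves the cyclic enol ether 22. The closest known reaction type is the Brønsted-acid-catalysed Friedel–Crafts alkylation/cyclodehydration of electron-rich phenols and naphthols with enones to 4-aryl-4H-chromenes, including chiral-acid variants; a chalcone whose β-aryl group is di-ortho-substituted lies at the hindered end of that scope, though its 2,6-dialkoxyaryl group helps to carry positive charge at the β-carbon. The single new stereocentre, C4, is set by the face of the β-carbon that the chiral acid leaves open, the stereocentres of both fragments being too remote to do more than make the pairing matched or mismatched; a minor C4 epimer would be a diastereomer and separable. The step needs the 4→6 connectivity and C- rather than O-alkylation: the para carbon of the phenol is occupied by the catechinyl group and the two ortho carbons are equivalent by the local symmetry of the ring, and oxa-Michael addition is reversible whereas only the C-adduct can cyclodehydrate.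

Step 15
Reactants: 22 protected 4H-chromene trimer
Product: 24 8-bromo-tetradeca-O-benzyl trimer whose middle unit is a 2,3-trans-3,4-trans flavan-3-ol (free 3-OH), via C3 alkylborane 23 (not isolated)
Conditions: BH3·SMe2 (5 equiv), THF, 0 °C to rt; then NaBO3·4H2O, H2O, rt
Reagents that add atoms: sodium perborate tetrahydrate (NaBO3·4H2O), [Na+].[O-]OB=O.O.O.O.O (hydroxyl oxygen)
Why: Hydroboration–oxidation of the enol ether should place boron on C3 and hydrogen on C2 by syn addition on the face anti to the bulky C4 aryl group, and oxidation with retention then gives the 3β-hydroxyl trans to both the C4 aryl and the C2 aryl group (C2 R, C3 S).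

Step 16
Reactants: 24 8-bromo-tetradeca-O-benzyl trimer
Product: 25 catechin-(4α→6)-catechin-(4α→6)-epicatechin (CNP0163146.3)
Conditions: H2 (1 atm), Pd(OH)2 on carbon (20 wt %), Et3N, THF/MeOH/H2O, rt
Reagents that add atoms: none
Why: Hydrogenolysis should remove the fourteen benzyl ethers and the aryl bromide in one operation, with Et3N taking up HBr so that the acid-labile interflavan bonds are not cleaved and no stereocentre is touched.

**Compound list**

1 | (+)-catechin | O[C@H]1Cc2c(O)cc(O)cc2O[C@@H]1c1ccc(O)c(O)c1 | starting material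
2 | 5,7,3',4'-tetra-O-benzyl-(+)-catechin | O[C@H]1Cc2c(OCc9ccccc9)cc(OCc9ccccc9)cc2O[C@@H]1c7ccc(OCc9ccccc9)c(OCc9ccccc9)c7 | intermediate
3 | 3,5,7,3',4'-penta-O-benzyl-(+)-catechin | c9ccccc9COc1cc(OCc9ccccc9)c2c(c1)O[C@H](c7ccc(OCc9ccccc9)c(OCc9ccccc9)c7)[C@@H](OCc9ccccc9)C2 | intermediate
4 | (2R,3S,4S)-3,5,7,3',4'-pentakis(benzyloxy)-4-(2-ethoxyethoxy)flavan | c9ccccc9COc1cc(OCc9ccccc9)c2c(c1)O[C@H](c7ccc(OCc9ccccc9)c(OCc9ccccc9)c7)[C@@H](OCc9ccccc9)[C@H]2OCCOCC | intermediate
5 | phloroglucinol | Oc1cc(O)cc(O)c1 | starting material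
6 | 3,5-bis(benzyloxy)phenol | Oc1cc(OCc9ccccc9)cc(OCc9ccccc9)c1 | intermediate
7 | [3,5-bis(benzyloxy)phenoxy]triisopropylsilane | CC(C)[Si](C(C)C)(C(C)C)Oc1cc(OCc9ccccc9)cc(OCc9ccccc9)c1 | intermediate
8 | penta-O-benzylcatechin with 2,6-bis(benzyloxy)-4-(triisopropylsilyloxy)phenyl at C4α | c9ccccc9COc1cc(OCc9ccccc9)c2c(c1)O[C@H](c7ccc(OCc9ccccc9)c(OCc9ccccc9)c7)[C@@H](OCc9ccccc9)[C@@H]2c1c(OCc9ccccc9)cc(O[Si](C(C)C)(C(C)C)C(C)C)cc1OCc9ccccc9 | intermediate
9 | 4-(penta-O-benzylcatechin-4α-yl)-3,5-bis(benzyloxy)phenol | c9ccccc9COc1cc(OCc9ccccc9)c2c(c1)O[C@H](c7ccc(OCc9ccccc9)c(OCc9ccccc9)c7)[C@@H](OCc9ccccc9)[C@@H]2c1c(OCc9ccccc9)cc(O)cc1OCc9ccccc9 | intermediate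
10 | (−)-epicatechin | O[C@@H]1Cc2c(O)cc(O)cc2O[C@@H]1c1ccc(O)c(O)c1 | starting material
11 | 5,7,3',4'-tetra-O-benzyl-(−)-epicatechin | O[C@@H]1Cc2c(OCc9ccccc9)cc(OCc9ccccc9)cc2O[C@@H]1c7ccc(OCc9ccccc9)c(OCc9ccccc9)c7 | intermediate
12 | 3,5,7,3',4'-penta-O-benzyl-(−)-epicatechin | c1c(OCc9ccccc9)cc3c(c1OCc9ccccc9)C[C@@H](OCc9ccccc9)[C@@H](c7ccc(OCc9ccccc9)c(OCc9ccccc9)c7)O3 | intermediate
13 | 8-bromo-3,5,7,3',4'-penta-O-benzylepicatechin | c1c(OCc9ccccc9)c(Br)c3c(c1OCc9ccccc9)C[C@@H](OCc9ccccc9)[C@@H](c7ccc(OCc9ccccc9)c(OCc9ccccc9)c7)O3 | intermediate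
14 | C6 N,N-dimethyliminium chloride of 13 | C[N+](C)=Cc1c(OCc9ccccc9)c(Br)c3c(c1OCc9ccccc9)C[C@@H](OCc9ccccc9)[C@@H](c7ccc(OCc9ccccc9)c(OCc9ccccc9)c7)O3.[Cl-] | intermediate
15 | 8-bromo-6-formyl-3,5,7,3',4'-penta-O-benzylepicatechin | O=Cc1c(OCc9ccccc9)c(Br)c3c(c1OCc9ccccc9)C[C@@H](OCc9ccccc9)[C@@H](c7ccc(OCc9ccccc9)c(OCc9ccccc9)c7)O3 | intermediate
16 | 3',4'-dihydroxyacetophenone | CC(=O)c1ccc(O)c(O)c1 | starting material
17 | 3',4'-bis(benzyloxy)acetophenone | CC(=O)c1ccc(OCc9ccccc9)c(OCc9ccccc9)c1 | intermediate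
18 | aldol adduct of 15 and 17 (carbinol centre: both epimers) | O=C(c7ccc(OCc9ccccc9)c(OCc9ccccc9)c7)CC(O)c1c(OCc9ccccc9)c(Br)c3c(c1OCc9ccccc9)C[C@@H](OCc9ccccc9)[C@@H](c7ccc(OCc9ccccc9)c(OCc9ccccc9)c7)O3 | intermediate
19 | (E)-chalcone from 8-bromo-6-formylepicatechin pentabenzyl ether | O=C(c7ccc(OCc9ccccc9)c(OCc9ccccc9)c7)/C=C/c1c(OCc9ccccc9)c(Br)c3c(c1OCc9ccccc9)C[C@@H](OCc9ccccc9)[C@@H](c7ccc(OCc9ccccc9)c(OCc9ccccc9)c7)O3 | intermediate
20 | ketone adduct (C4–C4a bond formed, ring C open) | c9ccccc9COc1cc(OCc9ccccc9)c2c(c1)O[C@H](c7ccc(OCc9ccccc9)c(OCc9ccccc9)c7)[C@@H](OCc9ccccc9)[C@@H]2c1c(OCc9ccccc9)cc(O)c(c1OCc9ccccc9)[C@@H](c1c(OCc9ccccc9)c(Br)c3c(c1OCc9ccccc9)C[C@@H](OCc9ccccc9)[C@@H](c7ccc(OCc9ccccc9)c(OCc9ccccc9)c7)O3)CC(=O)c7ccc(OCc9ccccc9)c(OCc9ccccc9)c7 | intermediate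
21 | cyclic hemiketal (2-hydroxyflavan middle unit; C2: both epimers) | c9ccccc9COc1cc(OCc9ccccc9)c2c(c1)O[C@H](c7ccc(OCc9ccccc9)c(OCc9ccccc9)c7)[C@@H](OCc9ccccc9)[C@@H]2c1c(OCc9ccccc9)cc2c(c1OCc9ccccc9)[C@@H](c1c(OCc9ccccc9)c(Br)c3c(c1OCc9ccccc9)C[C@@H](OCc9ccccc9)[C@@H](c7ccc(OCc9ccccc9)c(OCc9ccccc9)c7)O3)CC(O)(c7ccc(OCc9ccccc9)c(OCc9ccccc9)c7)O2 | intermediate
22 | protected trimer, middle unit a 2,4-diaryl-4H-chromene (lower unit 4α) | c9ccccc9COc1cc(OCc9ccccc9)c2c(c1)O[C@H](c7ccc(OCc9ccccc9)c(OCc9ccccc9)c7)[C@@H](OCc9ccccc9)[C@@H]2c1c(OCc9ccccc9)cc2c(c1OCc9ccccc9)[C@@H](c1c(OCc9ccccc9)c(Br)c3c(c1OCc9ccccc9)C[C@@H](OCc9ccccc9)[C@@H](c7ccc(OCc9ccccc9)c(OCc9ccccc9)c7)O3)C=C(c7ccc(OCc9ccccc9)c(OCc9ccccc9)c7)O2 | intermediate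
23 | C3 alkylborane of the middle unit (boron 3β) | c9ccccc9COc1cc(OCc9ccccc9)c2c(c1)O[C@H](c7ccc(OCc9ccccc9)c(OCc9ccccc9)c7)[C@@H](OCc9ccccc9)[C@@H]2c1c(OCc9ccccc9)cc2c(c1OCc9ccccc9)[C@@H](c1c(OCc9ccccc9)c(Br)c3c(c1OCc9ccccc9)C[C@@H](OCc9ccccc9)[C@@H](c7ccc(OCc9ccccc9)c(OCc9ccccc9)c7)O3)[C@H](B)[C@@H](c7ccc(OCc9ccccc9)c(OCc9ccccc9)c7)O2 | intermediate
24 | 8-bromo-tetradeca-O-benzyl catechin-(4α→6)-catechin-(4α→6)-epicatechin, free 3-OH on the middle unit | c9ccccc9COc1cc(OCc9ccccc9)c2c(c1)O[C@H](c7ccc(OCc9ccccc9)c(OCc9ccccc9)c7)[C@@H](OCc9ccccc9)[C@@H]2c1c(OCc9ccccc9)cc2c(c1OCc9ccccc9)[C@@H](c1c(OCc9ccccc9)c(Br)c3c(c1OCc9ccccc9)C[C@@H](OCc9ccccc9)[C@@H](c7ccc(OCc9ccccc9)c(OCc9ccccc9)c7)O3)[C@H](O)[C@@H](c7ccc(OCc9ccccc9)c(OCc9ccccc9)c7)O2 | intermediate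
25 | catechin-(4α→6)-catechin-(4α→6)-epicatechin (CNP0163146.3) | Oc1cc(O)c2c(c1)O[C@H](c1ccc(O)c(O)c1)[C@@H](O)[C@@H]2c1c(O)cc2c(c1O)[C@@H](c1c(O)cc3c(c1O)C[C@@H](O)[C@@H](c1ccc(O)c(O)c1)O3)[C@H](O)[C@@H](c1ccc(O)c(O)c1)O2 | target

**Step count and risk**

Total steps: 16. Longest linear sequence: 8 steps (1, 2, 3, 6, 7, 14, 15, 16; the epicatechin branch 8, 9, 10, 11, 13, 14, 15, 16 is equally long).

Steps most likely to fail:

1. Step 14. The phenol may add too slowly to the doubly ortho-substituted β-carbon, the catalyst may discriminate poorly between the two faces when the pairing with the chiral fragments is mismatched, or the acid may cleave the upper unit from its phloroglucinol ring. The fallback brings in the middle unit as catechin itself and forms both interflavan bonds by Lewis-acid C4 arylation, which is established for 4→6 links when C8 is blocked by bromine. It sets out from 3, 4 and 13 and returns at 25. NBS (CH2Cl2, −78 °C) would brominate 3 at C8 to give 8-bromo-3,5,7,3',4'-penta-O-benzylcatechin F1. DDQ with 2-ethoxyethanol would convert this into its 4β-(2-ethoxyethoxy) ether F2. Me3SiOTf (CH2Cl2, −78 °C) with an excess of 13, whose only free ring A carbon is C6, should give the 4α→6 dimer 8-bromocatechin-(4α→6)-8-bromoepicatechin decabenzyl ether F3; the excess of 13 suppresses self-condensation of F2. The only free ring A carbon of F3 is C6 of its catechin unit, so a second Me3SiOTf coupling with 4 should give the fully benzylated dibromo trimer F4. Hydrogenolysis of F4 under the conditions of step 16 gives 25.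

2. Step 15. Borane may add slowly beside the congested C4, may not distinguish the two faces well enough, or the C3 borane may eliminate across C2–O1 and open ring C. The fallback sets out from 22 and returns at 24. Dimethyldioxirane (acetone/CH2Cl2, −40 °C) would epoxidise the enol ether anti to the C4 aryl group to give the 2β,3β-epoxide F5, used cold without purification. i-Bu2AlH (CH2Cl2, −78 °C) should then coordinate the epoxide oxygen, open the C2–O bond to the aryl-stabilised oxocarbenium ion and deliver hydride to C2 on the face of the departing oxygen, as alanes open glycal epoxides syn. This gives the same 2,3-trans-3,4-trans alcohol 24.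

3. Step 11. The chloroiminium ion may be too weak an electrophile for a brominated carbon flanked by two benzyloxy groups, and forcing conditions may start to formylate ring B. The fallback sets out from 13 and returns at 15. N-Iodosuccinimide with catalytic CF3CO2H (CH2Cl2, 0 °C) would iodinate C6 to give 8-bromo-6-iodo-3,5,7,3',4'-penta-O-benzylepicatechin F6; halogenation at C6 after C8 is the normal course for these ethers. i-PrMgCl·LiCl (THF, −40 °C) should exchange only the iodine to give the C6 arylmagnesium chloride F7, and DMF followed by aqueous NH4Cl gives aldehyde 15.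

**Further compounds**

F1 | step 14 | 8-bromo-3,5,7,3',4'-penta-O-benzylcatechin | c9ccccc9COc1cc(OCc9ccccc9)c2c(c1Br)O[C@H](c7ccc(OCc9ccccc9)c(OCc9ccccc9)c7)[C@@H](OCc9ccccc9)C2
F2 | step 14 | 8-bromo-3,5,7,3',4'-pentakis(benzyloxy)-4β-(2-ethoxyethoxy)flavan (catechin series) | c9ccccc9COc1cc(OCc9ccccc9)c2c(c1Br)O[C@H](c7ccc(OCc9ccccc9)c(OCc9ccccc9)c7)[C@@H](OCc9ccccc9)[C@H]2OCCOCC
F3 | step 14 | 8-bromocatechin-(4α→6)-8-bromoepicatechin decabenzyl ether | c1c(OCc9ccccc9)c(Br)c2c(c1OCc9ccccc9)[C@@H](c1c(OCc9ccccc9)c(Br)c3c(c1OCc9ccccc9)C[C@@H](OCc9ccccc9)[C@@H](c7ccc(OCc9ccccc9)c(OCc9ccccc9)c7)O3)[C@H](OCc9ccccc9)[C@@H](c7ccc(OCc9ccccc9)c(OCc9ccccc9)c7)O2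
F4 | step 14 | catechin-(4α→6)-8-bromocatechin-(4α→6)-8-bromoepicatechin pentadecabenzyl ether | c9ccccc9COc1cc(OCc9ccccc9)c2c(c1)O[C@H](c7ccc(OCc9ccccc9)c(OCc9ccccc9)c7)[C@@H](OCc9ccccc9)[C@@H]2c1c(OCc9ccccc9)c(Br)c2c(c1OCc9ccccc9)[C@@H](c1c(OCc9ccccc9)c(Br)c3c(c1OCc9ccccc9)C[C@@H](OCc9ccccc9)[C@@H](c7ccc(OCc9ccccc9)c(OCc9ccccc9)c7)O3)[C@H](OCc9ccccc9)[C@@H](c7ccc(OCc9ccccc9)c(OCc9ccccc9)c7)O2
F5 | step 15 | 2β,3β-epoxide of the middle unit of 22 | c9ccccc9COc1cc(OCc9ccccc9)c2c(c1)O[C@H](c7ccc(OCc9ccccc9)c(OCc9ccccc9)c7)[C@@H](OCc9ccccc9)[C@@H]2c1c(OCc9ccccc9)cc2c(c1OCc9ccccc9)[C@@H](c1c(OCc9ccccc9)c(Br)c3c(c1OCc9ccccc9)C[C@@H](OCc9ccccc9)[C@@H](c7ccc(OCc9ccccc9)c(OCc9ccccc9)c7)O3)[C@@H]4O[C@]4(c7ccc(OCc9ccccc9)c(OCc9ccccc9)c7)O2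
F6 | step 11 | 8-bromo-6-iodo-3,5,7,3',4'-penta-O-benzylepicatechin | Ic1c(OCc9ccccc9)c(Br)c3c(c1OCc9ccccc9)C[C@@H](OCc9ccccc9)[C@@H](c7ccc(OCc9ccccc9)c(OCc9ccccc9)c7)O3
F7 | step 11 | C6 arylmagnesium chloride of 8-bromo-penta-O-benzylepicatechin | Cl[Mg]c1c(OCc9ccccc9)c(Br)c3c(c1OCc9ccccc9)C[C@@H](OCc9ccccc9)[C@@H](c7ccc(OCc9ccccc9)c(OCc9ccccc9)c7)O3
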